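The ratio to hold in your head is feed time over capture time, because it tells you whether a slow addition can leave the outcome alone.

| flask | substrate | first nucleophile | second nucleophile | remark | time |
|---|---|---|---|---|---|
| ochre | 0.27 M | 0.243 M | 0.284 M | run made earlier |  |
| grey | 0.27 M | 0.243 M | 0.19 M | run made earlier |  |
| violet | 0.27 M | 0.243 M | 0.43 M | run made earlier |  |
| green | 0.27 M | 0.49 M | 0.284 M | run made earlier |  |
| gamma | 0.27 M | 0.243 M (fed, over 3.0 h) | 0.284 M | all else is in the flask from the start; the feed brings no volume worth counting | 15 h |
| theta | 0.27 M (fed, over 3.0 h) | 0.243 M | 0.284 M | all else is in the flask from the start; the feed brings no volume worth counting | 15 h |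
| beta | 0.27 M | 0.243 M | 0.284 M | everything together at the start | 15 h |

- ochre (time / h: target / %, other capture product / %): 0.667: 24, 41; 2.00: 20, 55; 3.00: 13, 61; 5.00: 9, 65; 6.00: 13, 64; 10.0: 14, 65
- grey (time / h: target / %, other capture product / %): 2.00: 22, 46; 4.00: 18, 53; 6.00: 15, 55; 8.00: 15, 56; 10.0: 12, 61; 12.0: 12, 61
- violet (time / h: target / %, other capture product / %): 1.00: 24, 59; 1.50: 18, 61; 2.50: 15, 71; 4.00: 8, 70; 8.00: 11, 72; 12.0: 11, 67
- green (time / h: target / %, other capture product / %): 1.00: 29, 44; 2.00: 23, 49; 3.00: 20, 52; 6.00: 15, 55; 12.0: 12, 57

(standard deviation of a reading: 2 percentage points)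

- the numbers in the tables scatter with a standard deviation of 2 percentage points

* which flask leads in share of target in target plus other capture product ("all alike" within 1.5 percentage points) (gamma / theta / beta / all alike)
* share of target in target plus other capture product at the end, gamma
* share of target in target plus other capture product at the end, theta
* share of target in target plus other capture product at the end, beta

Read the capture time from the ochre run. The sum of target and other capture product stands at 65.0 % after 0.667 h and at 79.0 % in the last reading. If that gap closes exponentially, it shrinks by a factor of two every 0.267 h, a reading that carries the scatter. The feed time 3.0 h over this gives 11.2: that is the dosing ratio, feed time over capture half-life, a Damköhler number.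

So the feed is far slower than capture, and I don't expect the flasks to match. In gamma, the steady feed has brought in 8.90 % of the first nucleophile after one capture half-life, so second nucleophile should take the early substrate and gamma should trail beta. In theta, substrate comes in over the length of the feed, so its later portions meet whatever first nucleophile remains. Green, with 0.49 M in place of 0.243 M, reads 29 % target at 1.00 h against 24 % at 0.667 h in ochre, which suggests first nucleophile doesn't last. My order is therefore beta, gamma, theta.

The forecast differs, saying “Feeding changes the early path only” and giving 15.5 % for gamma, 15.5 % for theta and 15.5 % for beta, so all alike.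

The flasks give 11.1 % for gamma, 3.91 % for theta and 15.5 % for beta, so beta leads.

    substrate ⇌ intermediate (K = 0.00970, k = 0.00300 s⁻¹)
    first nucleophile + intermediate → target (k = 0.420 M⁻¹ s⁻¹)
    second nucleophile + intermediate → other capture product (k = 0.190 M⁻¹ s⁻¹)
    second nucleophile ⇌ dormant form (K = 0.410, k = 4.10 × 10⁻⁵ s⁻¹)
    2 first nucleophile → homo dimer (k = 0.00460 M⁻¹ s⁻¹)
    target ⇌ isomer of the product (K = 1.90, k = 1.30 × 10⁻⁴ s⁻¹)

At a dosing ratio of 11.2, gamma ends below beta. The same gamma dosed over 0.300 h has a ratio of 1.12 and gives 16.2 %, while over 9.00 h the ratio is 33.7 and it gives 7.16 %. Theta's gap of 12 points below beta comes in part from two steps acting together, the joining of first nucleophile into homo dimer and the return of isomer of the product to target. Without that return the gap is 0.035 points, and without the homo dimer path it is −2.5 points.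

Readings and results are calculated from invented constants; scatter was added.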